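You charge 1.20 mM of free base against 1.10 mM of protonated nucleophile and 1.0 mM of electrophile, and the free nucleophile has to come out of those amounts.

    electrophile + nucleophile → acid set free + target (k1 = 1300 M⁻¹ s⁻¹)
    nucleophile + acid set free ⇌ protonated nucleophile, settled at all times (K2 = 6.4 × 10⁶ M⁻¹)
    acid set free + free base ⇌ salt of the base, settled at all times (K3 = 1.3 × 10⁵ M⁻¹)
    2 electrophile → self-condensation product (k4 = 98 M⁻¹ s⁻¹)

electrophile 1.0 mM; free base 1.20 mM; protonated nucleophile 1.10 mM; time 10 s

- a species is counted by the electrophile in it: one self-condensation product counts as two
- a doubled species enters its step squared and goes two at a time
- run time (flask): 10 s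

* part of the electrophile that has reacted at 10 s
* share of the unused nucleophile that is free and not bound as protonated nucleophile, at 10 s

- The bench rule says that one free base frees one nucleophile, so it promises you 1.10 mM of free nucleophile.
- That rule needs the free base to bind acid more tightly than the nucleophile does. Take Q, the constant of the base balance over that of the nucleophile balance. It is 0.0203, far below one, so the rule fails in this flask.
- Q is also the constant of the exchange of protonated nucleophile and free base into nucleophile and salt. Neglecting what is used, the square root of Q times the two charges gives 0.164 mM. Subtracting that from both charges and repeating gives 0.140 mM at the start.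
- Now divide the coupling rate by the rate at which self-condensation loses electrophile. Time drops out, and the split S remains: S = g[N]/[E], with [N] free nucleophile and [E] electrophile.
- Self-condensation loses two electrophile per turn, so its loss constant is 196 M⁻¹ s⁻¹. With the coupling constant 1300 M⁻¹ s⁻¹, that gives the selectivity factor, a ratio of rate constants, g = 6.63.
- In this flask S starts at 0.931, which sends 48.2% of the electrophile then reacting to the target. My reckoning stops here: S tells you where electrophile goes, not how much has gone.
- The forecast gave 73.5% reacted (70% to 77%) and 2.4% free (2% to 2.9%): “Self-condensation starts at a similar rate but then dominates”.
- The flask gives 74.7% reacted and 2.36% free. At 1.54 s the rate ratio stands at 0.52, and at 10.0 s, with 0.0197 mM of nucleophile and electrophile at 25.3% of its charge, S reads 0.516; this flask holds 26.7% target and 48.0% self-condensation product. In the neighbour charged with 4.8 mM of free base, S reads 1.70 at 10.0 s, and that flask holds 34.9% self-condensation product and 47.5% target.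

The numbers of this flask are those of an exercise; what happens was integrated by code.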